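The runs stem from a simulated flask with constants of no real substance; scatter was added.

| flask | X | J | Z | remark | time |
|---|---|---|---|---|---|
| north-east | 11 mM | 5.5 mM | 5.5 mM | the very flask that is asked about, followed so far |  |
| south-west | 22 mM | 5.5 mM | 5.5 mM | run made earlier |  |
| flask | 11 mM | 5.50 mM | 5.50 mM |  | 20 h |

| run | time / h | X / % | Q / % |
|---|---|---|---|
| north-east | 0.500 | 80.2 | 0.5 |
| north-east | 1.00 | 81.5 | 0.2 |
| north-east | 1.50 | 82.2 | 0.2 |
| north-east | 2.50 | 82.8 | 0.4 |
| north-east | 3.00 | 81.5 | 0.2 |
| north-east | 4.00 | 81.3 | 1.5 |
| south-west | 0.833 | 87.4 | 0.1 |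
| south-west | 2.00 | 87.7 | 0.5 |
| south-west | 4.00 | 87.7 | 0 |
| south-west | 6.00 | 87.2 | 0.7 |
| south-west | 8.00 | 87.6 | 0 |
| south-west | 12.0 | 87.6 | 0 |
| south-west | 15.0 | 87.5 | 0 |

(readings scatter by 0.5 percentage points)

- which holds at 20 h: what has brought the reaction to rest, or that it has not come to rest (all of X has reacted / it is still moving / forward and back rates have come level / J has run out first)
- part of the X gone at 20 h

- the reaction counts as stopped when no species that holds the X changes by six tenths of a point or more over the second half of the time

1. I almost read the flat X as J spent. One-for-one, that takes X down to 50.0 % of its charge, but the north-east run stood at 81.3 % at 4.00 h.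

2. The south-west run held X flat from 0.833 h to 15.0 h. Its mean gave f, the part of X gone: 12.5 %. One-for-one, that left J at 50.1 % of its charge and brought Z to 150 % of its own.

3. So I took a single exchange at rest. With x the part of X left, and j, z the amounts of J and Z as parts of the charged J (in this run Z was charged equal to J), the exchange quotient z·f/(j·x), an apparent equilibrium constant, read 0.426 in the south-west run.

4. Solved for the north-east charges, that quotient gave 17.2 % of X gone.

5. The weak link was the borrowed quotient. The north-east mean read 18.4 % gone, a gap of 1.2 percentage points, and one reading is good to 0.5 points. So I kept the north-east exchange quotient, 0.489.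

6. The forecast said forward and back rates have come level, with 18 % gone, between 16.5 % and 20.5 %: “This is therefore an equilibrium, not exhaustion of J or X.”

7. The flask gave forward and back rates have come level, with 18.3 % gone.

    X + J ⇌ Z + L (K = 0.550, k = 94.0 M⁻¹ min⁻¹)
    L + J ⇌ Z + G (K = 1.20, k = 4.60 M⁻¹ min⁻¹)
    G + J ⇌ Z + Q (K = 0.930, k = 120 M⁻¹ min⁻¹)
    Q + J ⇌ Z + E (K = 6.30, k = 18.0 M⁻¹ min⁻¹)
    Q ⇌ D (K = 0.910, k = 0.620 min⁻¹)

One proven reason for the rest is the undoing of Z + L into X + J. The forecast goes wrong if that undoing is struck out: the ending changes, and conversion goes from 18.3 % to 50.0 %. In the asked flask 18.3 % gives a one-for-one quotient of 0.482, yet J stands at 41 % of its charge, lower than the one-for-one 63.4 %. So the quotient lumps several exchanges together.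

In the neighbour flask with 1.4 mM of J, its X, Z and time as in the asked flask, 0.489 gave 5.76 % of X gone. The computed neighbour gave 6.00 %.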